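**Retrosynthetic overview**
- The target comes from N–O cleavage of a TEMPO-capped dihydrobenzofuran. That ring is closed by a 5-exo-trig aryl-radical cyclisation/TEMPO capture of an o-iodoaryl 1-arylallyl ether, which forms C3–C3a and sets C3 trans to C2.
- The C2 stereocentre comes from an Ir-catalysed enantioselective allylic etherification of 5-iodovanillin with a sinapyl methyl carbonate that already carries the complete, unprotected erythro glycerol unit.
- The erythro (7S,8R) aryl-glycerol ether comes from an auxiliary-controlled anti-aldol of an N-(aryloxyacetyl)oxazolidinone with vanillin, followed by NaBH4 cleavage.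
- All three arenes come from catechol along one trunk: guaiacol → vanillin → 5-iodovanillin → syringaldehyde (→ sinapyl alcohol).
- Ring order: the benzene rings are carried intact; the dihydrofuran is the only ring formed (step 13, penultimate).

Assumption: the Evans auxiliary, the Ir ligand, Bu3SnH and TEMPO are treated as reagents; the senses of induction stated in steps 10 and 12 are assigned from transition-state reasoning and recalled precedent, not verified, and a reversed sense would only require the antipodal auxiliary or ligand.

**Route**

Step 1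
Reactants: 1 catechol
Product: 2 guaiacol (2-methoxyphenol)
Conditions: MeI (1.0 equiv), K2CO3 (1.0 equiv), acetone, reflux
Reagents that add atoms: iodomethane, CI
Why: Williamson mono-O-methylation with limiting MeI; veratrole and unreacted catechol are removed by base/water partition and distillation.

Step 2
Reactants: 2 guaiacol; 3 glyoxylic acid
Product: 4 vanillin
Conditions: aq. NaOH, 30 °C; then CuSO4 (cat.), air, 95 °C; H2SO4 work-up (one pot)
Reagents that add atoms: none
Why: para-selective hydroxyalkylation of the phenoxide gives the mandelic acid, which undergoes Cu-catalysed oxidative decarboxylation to the aldehyde (the industrial glyoxylic acid vanillin process).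

Step 3
Reactants: 4 vanillin
Product: 5 5-iodovanillin (4-hydroxy-3-iodo-5-methoxybenzaldehyde)
Conditions: I2, KI, NaHCO3, H2O, rt
Reagents that add atoms: iodine, II
Why: electrophilic aromatic iodination at the only free position ortho to the phenoxide.

Step 4
Reactants: 5 5-iodovanillin
Product: 6 syringaldehyde
Conditions: NaOMe (5 equiv), CuCl (0.3 equiv), DMF/MeOH, 110 °C
Reagents that add atoms: sodium methoxide, [Na+].[O-]C
Why: Ullmann-type Cu-catalysed methoxylation of the aryl iodide; the phenoxide protects the aldehyde from Cannizzaro chemistry.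

Step 5
Reactants: 6 syringaldehyde; 7 methyl hydrogen malonate
Product: 8 methyl (E)-sinapate
Conditions: pyridine, piperidine (cat.), 90 °C
Reagents that add atoms: none
Why: Knoevenagel–Doebner condensation with decarboxylation gives the (E)-cinnamate.

Step 6
Reactants: 8 methyl (E)-sinapate
Product: 9 (E)-sinapyl alcohol
Conditions: DIBAL-H (4 equiv), PhMe, 0 °C
Reagents that add atoms: none
Why: clean 1,2-reduction of the cinnamate; the aluminium phenoxide is inert.

Step 7
Reactants: 10 bromoacetyl bromide
Product: 11 (R)-4-benzyl-3-(bromoacetyl)oxazolidin-2-one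
Conditions: (R)-4-benzyl-2-oxazolidinone, n-BuLi, THF, −78 °C
Reagents that add atoms: (R)-4-benzyl-2-oxazolidinone (recoverable auxiliary, expelled in step 11), O=C1N[C@H](Cc2ccccc2)CO1
Why: N-acylation of the lithiated auxiliary at the acyl bromide, which is far more electrophilic than the CH2Br.

Step 8
Reactants: 9 sinapyl alcohol; 11 bromoacetyl imide
Product: 12 (R)-4-benzyl-3-{2-[4-((E)-3-hydroxyprop-1-enyl)-2,6-dimethoxyphenoxy]acetyl}oxazolidin-2-one
Conditions: K2CO3, acetone, rt, N2
Reagents that add atoms: none
Why: chemoselective SN2 O-alkylation of the phenoxide (pKa ≈ 10) by the α-bromo imide; the allylic alcohol is not deprotonated.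

Step 9
Reactants: 12
Product: 13 (E)-3-{4-[2-((R)-4-benzyl-2-oxooxazolidin-3-yl)-2-oxoethoxy]-3,5-dimethoxyphenyl}allyl methyl carbonate
Conditions: ClCO2Me, pyridine, CH2Cl2, 0 °C
Reagents that add atoms: methyl chloroformate, COC(=O)Cl
Why: acylation of the only hydroxyl installs the leaving group for step 12.

Step 10
Reactants: 13; 4 vanillin
Product: 14 anti-aldol adduct, (2S,3S)-3-hydroxy-3-(4-hydroxy-3-methoxyphenyl)-2-aryloxypropanoyl imide of the (R)-auxiliary (aryl = 2,6-dimethoxy-4-[(E)-3-(methoxycarbonyloxy)prop-1-enyl]phenyl)
Conditions: 4 pre-silylated in the flask (TMSCl, Et3N, EtOAc); then 13, MgCl2 (0.2–1.0 equiv), Et3N, TMSCl, EtOAc, 23 °C; then THF/1 M HCl (5:1), 0 °C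
Reagents that add atoms: none (both TMS groups are removed in the work-up)
Why: Proposed new method: extension of the Evans MgCl2/Et3N/TMSCl anti-aldol (established for N-propionyl-type oxazolidinones with non-enolisable aryl aldehydes, the closest known reaction) to an N-(aryloxyacetyl)imide; soft enolisation should give the Mg-chelated Z-enolate, which adds to the in situ O-TMS vanillin through a boat-like transition state on the face opposite the benzyl group to give the 2,3-anti (erythro) adduct, with the (R)-auxiliary predicted to give (2S,3S), and TMSCl silylates the aldolate to turn Mg over.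

Step 11
Reactants: 14
Product: 15 (E)-3-{4-[((1S,2R)-1,3-dihydroxy-1-(4-hydroxy-3-methoxyphenyl)propan-2-yl)oxy]-3,5-dimethoxyphenyl}allyl methyl carbonate
Conditions: NaBH4 (excess), THF/H2O 4:1, 0 °C → rt
Reagents that add atoms: none
Why: borohydride reductive cleavage of the N-acyloxazolidinone gives the primary alcohol and returns the auxiliary without touching the carbonate; no stereocentre is involved (the C8 descriptor changes from S to R only through CIP priorities).

Step 12
Reactants: 15; 5 5-iodovanillin
Product: 16 4-{[(R)-1-(4-{[(1S,2R)-1,3-dihydroxy-1-(4-hydroxy-3-methoxyphenyl)propan-2-yl]oxy}-3,5-dimethoxyphenyl)allyl]oxy}-3-iodo-5-methoxybenzaldehyde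
Conditions: [Ir(cod)Cl]2 (2 mol %), (Ra,Rc,Rc)-BINOL bis(1-phenylethyl)phosphoramidite (4 mol %, pre-activated with n-PrNH2, then evaporated), sodium salt of 5 (1.5 equiv) + free 5 (1.0 equiv), THF, 35 °C
Reagents that add atoms: none
Why: Hartwig-type Ir-catalysed enantioselective allylic etherification, in which the aryloxide attacks the substituted terminus of the Ir π-allyl under catalyst control to give the (R)-branched ether; excess free 5 (much more acidic than the guaiacyl OH) buffers the methoxide released, so only the iodovanillinate is nucleophilic.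

Step 13
Reactants: 16
Product: 17 (2R,3S)-2-(4-{[(1S,2R)-1,3-dihydroxy-1-(4-hydroxy-3-methoxyphenyl)propan-2-yl]oxy}-3,5-dimethoxyphenyl)-7-methoxy-3-{[(2,2,6,6-tetramethylpiperidin-1-yl)oxy]methyl}-2,3-dihydrobenzofuran-5-carbaldehyde
Conditions: Bu3SnH (portionwise, 3–5 equiv), TEMPO (5–6 equiv), PhH, 65 °C
Reagents that add atoms: TEMPO, CC1(C)CCCC(C)(C)N1[O]
Why: iodine abstraction gives the aryl radical, whose 5-exo-trig cyclisation onto the vinyl group outruns all bimolecular traps and forms C3–C3a through a chair-like Beckwith–Houk transition state with the C2-aryl pseudo-equatorial (2,3-trans, so 3S from 2R); the primary radical is captured by TEMPO (Boger-type TEMPO-terminated aryl radical cyclisation), and the free phenol, diol and aldehyde are poor partners for these radicals.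

Step 14
Reactants: 17
Product: 18 target, (2R,3S)-2-(4-{[(1S,2R)-1,3-dihydroxy-1-(4-hydroxy-3-methoxyphenyl)propan-2-yl]oxy}-3,5-dimethoxyphenyl)-3-(hydroxymethyl)-7-methoxy-2,3-dihydrobenzofuran-5-carbaldehyde
Conditions: Zn dust, AcOH/THF/H2O 3:1:1, 50 °C
Reagents that add atoms: none
Why: reductive N–O cleavage of the alkoxyamine releases the primary alcohol (its oxygen comes from TEMPO); the electron-rich aryl aldehyde and the benzylic carbinols should tolerate the mild acid at this temperature.

**Compound list**
1 | catechol | Oc1ccccc1O | starting material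
2 | guaiacol | COc1ccccc1O | intermediate
3 | glyoxylic acid | O=CC(=O)O | starting material
4 | vanillin | COc1cc(C=O)ccc1O | intermediate
5 | 5-iodovanillin | COc1cc(C=O)cc(I)c1O | intermediate
6 | syringaldehyde | COc1cc(C=O)cc(OC)c1O | intermediate
7 | methyl hydrogen malonate | COC(=O)CC(=O)O | starting material
8 | methyl (E)-sinapate | COC(=O)/C=C/c1cc(OC)c(O)c(OC)c1 | intermediate
9 | (E)-sinapyl alcohol | OC/C=C/c1cc(OC)c(O)c(OC)c1 | intermediate
10 | bromoacetyl bromide | BrCC(=O)Br | starting material
11 | (R)-4-benzyl-3-(bromoacetyl)oxazolidin-2-one | O=C(CBr)N1C(=O)OC[C@H]1Cc1ccccc1 | intermediate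
12 | aryloxyacetyl imide with free allylic alcohol | O=C(COc1c(OC)cc(/C=C/CO)cc1OC)N1C(=O)OC[C@H]1Cc1ccccc1 | intermediate
13 | aryloxyacetyl imide allylic methyl carbonate | O=C(COc1c(OC)cc(/C=C/COC(=O)OC)cc1OC)N1C(=O)OC[C@H]1Cc1ccccc1 | intermediate
14 | (2S,3S)-anti-aldol imide | COc1cc([C@H](O)[C@@H](C(=O)N3C(=O)OC[C@H]3Cc3ccccc3)Oc2c(OC)cc(/C=C/COC(=O)OC)cc2OC)ccc1O | intermediate
15 | (1S,2R)-erythro diol cinnamyl carbonate | COc1cc([C@H](O)[C@@H](CO)Oc2c(OC)cc(/C=C/COC(=O)OC)cc2OC)ccc1O | intermediate
16 | (R)-branched o-iodoaryl allyl ether | COc1cc([C@H](O)[C@@H](CO)Oc2c(OC)cc([C@@H](C=C)Oc3c(OC)cc(C=O)cc3I)cc2OC)ccc1O | intermediate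
17 | (2R,3S)-TEMPO-capped dihydrobenzofuran | COc1cc([C@H](O)[C@@H](CO)Oc2c(OC)cc([C@@H]3Oc4c(OC)cc(C=O)cc4[C@H]3CON5C(C)(C)CCCC5(C)C)cc2OC)ccc1O | intermediate
18 | CID 53356209 | COc1cc([C@H](O)[C@@H](CO)Oc2c(OC)cc([C@@H]3Oc4c(OC)cc(C=O)cc4[C@H]3CO)cc2OC)ccc1O | target

**Totals**
Total steps: 14. Longest linear sequence: 13 (steps 1–6 and 8–14; step 7 is a one-step side branch, and vanillin and 5-iodovanillin re-enter from the same trunk).

**Three steps most likely to fail, with fallbacks**
1. Step 10 (anti-aldol on an aryloxyacetyl imide; Mg chelation by the 2,6-dimethoxyaryloxy group may erode rate or selectivity). Fallback: use the (S)-auxiliary with Bu2BOTf/i-Pr2NEt and O-silyl vanillin to get the Evans syn (threo, C8 correct) adduct, then invert C7 by Mitsunobu esterification/hydrolysis after masking the C9 hydroxyl; this is precedented on lignin dimers but costs about four steps.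
2. Step 12 (a hindered, acidic, di-ortho-substituted phenoxide on an unprotected polyol electrophile; possible slow attack or branched-to-linear erosion). Fallback: reverse the polarity of the ether formation by making the (S)-1-arylprop-2-en-1-ol (asymmetric vinyl addition to the corresponding ring-B aldehyde) and coupling it with 5 under Mitsunobu conditions with inversion.
3. Step 13 (modest trans:cis ratio or side reactions of the fully unprotected substrate). Fallback: move the cyclisation earlier, onto the simple O-TIPS sinapyl-derived (R)-allyl ether of 5 with the ring-C aldehyde as its dimethyl acetal, upgrade the trans isomer by crystallisation, then build the glycerol unit on the released phenol by the step 8/10/11 sequence.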